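In a one-step world the target made per catalyst charged climbs at one pace, whatever the catalyst charge at fixed c(starting material), and that was your hunch when you asked me for a quick number on these flasks.

| flask | starting material | free catalyst | remark | time |
|---|---|---|---|---|
| oak | 19 mM | 2.8 mM | run made earlier |  |
| alder | 27 mM | 2.8 mM | run made earlier |  |
| maple | 42 mM | 2.8 mM | run made earlier |  |
| cedar | 19 mM | 4.2 mM | run made earlier |  |
| zeta | 19 mM (fed, over 30.0 min) | 2.8 mM | a stirred flask in which starting material is dosed at a steady rate over 30.0 min without added volume, worked up at 30 min | 30 min |
| alpha | 19 mM | 2.8 mM | a single well-mixed tank run continuously and read at steady state, 90.0 min in it on average |  |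
| theta | 19 mM | 2.8 mM | a closed flask charged with all of it at once and left for 30 min | 30 min |
| gamma | 19 mM | 2.8 mM | a single well-mixed tank run continuously and read at steady state, 30 min in it on average |  |

- oak (time / min: target / %): 2.50: 0; 5.00: 3; 8.00: 4; 10.0: 3; 12.0: 5; 15.0: 10; 20.0: 11
- alder (time / min: target / %): 2.00: 0; 3.00: 0; 4.00: 1; 6.00: 4; 10.0: 5; 15.0: 4; 25.0: 10
- maple (time / min: target / %): 1.33: 1; 4.00: 1; 6.00: 1; 10.0: 2; 15.0: 9; 20.0: 5; 25.0: 12
- cedar (time / min: target / %): 2.00: 3; 4.00: 1; 6.00: 3; 12.0: 9; 25.0: 14

(readings scatter by 2 percentage points)

- the stated concentrations are those of everything mixed, before any reaction; amounts are the same in each set-up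
- the analysis behind the earlier runs scatters by 2 percentage points, standard deviation
- the feed brings no volume worth counting
- the earlier runs were made in a closed, stirred flask

* the set-up with the highest amount of target at the outlet or at the end, in percent of the starting material put in ("none" if the first two lie within 2 percentage points) (zeta / alpha / theta / gamma / none)
* amount of target at the outlet or at the end, in percent of the starting material put in, zeta
* amount of target at the outlet or at the end, in percent of the starting material put in, alpha
* amount of target at the outlet or at the end, in percent of the starting material put in, theta
* amount of target at the outlet or at the end, in percent of the starting material put in, gamma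

I counted turnovers. The last oak reading gave 0.0373 min⁻¹, and this was what I carried: the turnover pace, target made per catalyst charged and per minute. The cedar run, with 4.2 mM of free catalyst at the same c(starting material), read 0.0253 min⁻¹, lower than the oak run, which went against your hunch, though each reading scatters by 2 percentage points. The maple run, at 42 mM, read 0.0720 min⁻¹, higher than the oak run, so I let the pace follow c(starting material). Zeta, alpha, theta and gamma carry the oak run's 2.8 mM of free catalyst and 19 mM of starting material, so I used the oak pace.

At that pace I counted 1.12 turnovers for theta, which came to 16.5% of its charge. In zeta the starting material arrives steadily, so I took 0.560 turnovers, half of that count, or 8.25%. A tank runs at its outlet c(starting material), so its full-pace share comes down to that share over one plus itself, which gave gamma 14.2%. For alpha the full-pace share was 49.5%, which came down to 33.1%, so I put alpha first.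

The forecast said 8% for zeta, 33% for alpha, 15% for theta and 14% for gamma, with alpha ahead, adding “that estimate extrapolates beyond the data”.

The simulation put alpha ahead, with 9.25% for zeta, 36.8% for alpha, 15.6% for theta and 14.8% for gamma. After 30.0 min theta held 44.3% of its catalyst as resting dimer, the resting state there, more than in any other form. Alpha's turnover pace came to 0.0278 min⁻¹, lower than the oak reading, in a tank holding 56.9% of the starting material charged.

    catalyst intermediate → free catalyst + target (k = 0.00260 s⁻¹)
    2 catalyst intermediate ⇌ resting dimer, settled at all times (K = 1400 M⁻¹)
    starting material + free catalyst → catalyst intermediate (k = 0.210 M⁻¹ s⁻¹)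
    free catalyst → spent catalyst (k = 2.60 × 10⁻⁴ s⁻¹)

A neighbour of zeta charged with 0.70 mM of free catalyst, at my 0.560 turnovers, should have made 2.06% target. The simulation gave 3.36%, which is 0.913 turnovers per catalyst charged, more than I had counted.

(The runs stem from a simulated flask with constants of no real substance; noise was put on by code.)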